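## The problem

(7'S,8'S)-Nocomtal (17) is a 1,4-benzodioxane neolignan. Ring A is a benzene ring carrying the (E)-propenal chain (C7–C9) at C1, a methoxy group at C3 and the two dioxane oxygens O4 and O5. The dioxane ring is completed by C8' (bonded to O4, bearing the C9' hydroxymethyl group) and by benzylic C7' (bonded to O5, bearing ring C, a 4-hydroxy-3-methoxyphenyl group).

- **Regiochemistry.** The two oxygens of the unsymmetrical ring A catechol must be told apart: O4, flanked by the methoxy group, goes to C8', and O5 goes to C7'.
- **Stereochemistry.** C7' and C8' are adjacent, trans and both S. The trans arrangement is the stable one, so either centre can steer the other while one of them is still epimerisable, but the absolute sense must come from outside the molecule.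
- **Labile positions.** C7' is a benzylic aryl ether para to an oxygen substituent, so it ionises under acid and opens to a quinone methide under base once the ring C phenol is free. C8' is inert at the alcohol level and labile only while C9' is a carbonyl group.
- **Sensitive groups.** The cinnamaldehyde unit on ring A tolerates neither hydride nor amine catalysts and must come late; the ring C phenol must stay masked for most of the route.
- **Enabling feature.** The O5–C7' bond lies β to C9'. With C9' as an aldehyde, C7'–C8' becomes the double bond of a 2-aryloxycinnamaldehyde whose ring A O5 hydroxyl can reach C7' through a six-membered transition state. The dioxane ring and both stereocentres can then arise in one conjugate addition from a flat, achiral precursor.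

## Retrosynthesis

**C1–C7 bond (ring A to the propenal chain).** Target 17 is traced to its ring C methoxymethyl (MOM) ether 16, and 16 to aryl bromide 13 plus acrolein diethyl acetal 14. The enal could not survive the amine catalyst and the hydride used earlier, and a ring A aldehyde handle would have to be protected through a peracid step. A bromine atom is inert to all of that, and it is already present in a cheap ring A building block. The forward reaction is a Heck coupling that installs the three-carbon unit at the aldehyde oxidation level, followed by acidic removal of the MOM group.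

**C9' oxidation level.** Alcohol 13 comes from aldehyde 12 by hydride reduction. No skeletal bond is cut. The reduction is run in the flask in which 12 is formed, because only at the alcohol level are the C–O bond at C7' and the configuration at C8' safe.

**O5–C7' bond (key cut).** Aldehyde 12 is opened at O5–C7', with removal of the C8' hydrogen, to the achiral enal 11. The neighbouring cuts are weaker. Cutting O4–C8' would mean alkylating the hindered, doubly ortho-substituted O4 at a secondary carbon, and would need a pre-built stereocentre. Cutting both C–O bonds at once (catechol plus a 1,2-dielectrophile) leaves the O4/O5 regiochemistry open. The chosen cut removes the ring and both stereocentres in one stroke. It asks the forward reaction for an enantioselective 6-endo oxa-conjugate addition of a phenol to an α-branched, α-aryloxy enal, with trans protonation at C8'.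

**C7'=C8' double bond.** Enal 11 is the desilylated form of silyl ether 10, which is cut at the double bond to aryloxyacetaldehyde 7 and MOM-vanillin 9 (an aldol condensation). The cut is convergent, splits the molecule into its ring A and ring C halves, and needs no stereocontrol beyond the thermodynamic alkene geometry. O5 must be capped during the condensation so that no racemic ring closure occurs under the amine conditions; a triisopropylsilyl (TIPS) ether, removable with buffered fluoride, serves.

**O4–C8' bond and the O5 oxygen.** Aldehyde 7 is the hydrolysed form of acetal 6, the silyl ether of phenol 5. Phenol 5 comes from benzaldehyde 3 by Baeyer–Villiger oxidation, and 3 from 5-bromo-o-vanillin 1 and bromoacetaldehyde diethyl acetal 2 by O-alkylation. In 1 the bromine, the methoxy group and the O4 hydroxyl are already in place, and the formyl group is a latent O5. The two catechol oxygens are therefore distinguished from the first step, and the O4–C8' bond is made at a primary carbon. MOM-vanillin 9 is one protection step from vanillin 8.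

## Roads not taken

**Alternative 1: three-component oxonium ylide aldol.**
- *Cut:* O4–C8' and C7'–C8' together.
- *Key step:* Rh2(OAc)4 converts ethyl diazoacetate A2 into a carbene. The free O4 hydroxyl of the O5-silylated ring A phenol A1 captures it, and the oxonium ylide is intercepted by vanillin acetate A3 under a chiral BINOL-derived phosphoric acid. The product is the acyclic ester A4 with both stereocentres; no ring is formed.
- *Merits:* very convergent. Three simple pieces give the whole C7'–C8'–C9' backbone with the correct O4 attachment in one irreversible C–C bond-forming step. In that respect it is better than the chosen plan, whose stereo-defining C–O bond formation is reversible.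
- *Weak points:* A1 is a hindered, doubly ortho-substituted phenol. The simple 1,2-proton shift (plain O–H insertion) competes with aldehyde trapping. Acceptor-only diazo esters and electron-rich benzaldehydes are at the unfavourable end of this reaction class.
- *Stereochemical cost:* the ring must still be closed at O5–C7'. The C7' descriptor of A4 is already that of the target, so closure needs net retention. A Mitsunobu-type inversion would give the cis ring. In practice this means ionisation at C7' with thermodynamic trans control, which discards the C7' centre the catalyst set and leaves an ester α-centre (C8') as sole carrier of the absolute configuration.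
- *Comparison:* the chosen plan counters its reversibility by reducing the aldehyde in the same flask. It forms ring and stereocentres in a single event and needs no later closure.

**Alternative 2: dehydrogenative para-quinone methide closure.**
- *Cut:* also O5–C7', but with C7' as a methylene group in the precursor A5, which carries the C8' stereocentre, a silylated C9' alcohol and a ring A aldehyde.
- *Key step:* 2,3-dichloro-5,6-dicyano-1,4-benzoquinone or Ag2O oxidises the 4-alkyl-2-methoxyphenol of A5 to its quinone methide, and the ring A O5 hydroxyl adds to C7' to give the trans benzodioxane A6.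
- *Merits:* the closure is biomimetic and far better precedented than the chosen key step. Trans selectivity rests on thermodynamics. The ring C phenol needs no protecting group, and the ring A aldehyde allows the enal to be finished by a two-carbon olefination without palladium.
- *Weak points:* the closure only relays chirality. The C8' centre must be built beforehand, and joining the hindered O4 to a secondary carbon (Mitsunobu inversion of an enantiopure alcohol) is slow and prone to elimination. A5 has two free phenols and an aldehyde exposed to the oxidant. The quinone methide can tautomerise to the C7'=C8' styrene, which would erase C8'. The product is itself a para-hydroxybenzyl ether open to further oxidation.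
- *Comparison:* this road is the safer one for diastereocontrol. The chosen plan sets against it a shorter sequence, catalytic creation of all chirality from an achiral enal made by one condensation, and no stoichiometric chiral building block.

**Alternative 3: bromophenol plus cis-epoxide annulation.**
- *Cut:* O5–C7' and the aryl C4–O4 bond.
- *Key step:* the phenoxide of bromophenol A7 opens the enantiopure cis-epoxide A8 at benzylic C7' with inversion. The released C8' alkoxide is then joined to C4 by Pd(OAc)2-catalysed C–O coupling with a bulky ligand such as 2-di-tert-butylphosphino-2',4',6'-triisopropylbiphenyl, closing the ring to ester A9.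
- *Merits:* the stereochemistry is stereospecifically derived from a single epoxidation (inversion at C7', retention at C8', cis-epoxide to trans ring). Regiochemistry is fixed by where OH and Br sit on A7. On paper this is more secure stereocontrol than the chosen plan offers.
- *Weak points:* A8 is the epoxide of a very electron-rich styrene and ionises easily, which costs stereospecificity and invites rearrangement. It requires a Z-alkene and an enantioselective cis-epoxidation. The C–O coupling must take place at a bromide flanked by two ortho substituents with a secondary alkoxide that can undergo β-hydride elimination. The ester of A9 needs about three further steps to become the enal.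
- *Comparison:* two delicate steps and a longer sequence, against one delicate step in the chosen plan, which also has a racemic-closure fallback from the same precursor.

Key step: step 8

Assumption: the quinine-derived primary amine is taken to expose the C7' face that leads to the 7'S product; if the sense of induction proves opposite, the pseudo-enantiomeric 9-amino-9-deoxy-epi-quinidine is used in step 8 with no other change.

## Route

Step 1
Reactants: 1 5-bromo-2-hydroxy-3-methoxybenzaldehyde (5-bromo-o-vanillin); 2 2-bromo-1,1-diethoxyethane (bromoacetaldehyde diethyl acetal)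
Product: 3 5-bromo-2-(2,2-diethoxyethoxy)-3-methoxybenzaldehyde
Conditions: K2CO3, KI (cat.), DMF, 110 °C
Reagents that add atoms: none
Why: Williamson ether synthesis; the phenoxide of 1 displaces the primary bromide of 2 (iodide catalysis and heat compensate for the hindered, deactivated phenol), and the non-enolisable aldehyde and the aryl bromide are inert to carbonate.

Step 2
Reactants: 3 5-bromo-2-(2,2-diethoxyethoxy)-3-methoxybenzaldehyde
Product: 5 5-bromo-2-(2,2-diethoxyethoxy)-3-methoxyphenol, via aryl formate 4 (not isolated)
Conditions: mCPBA, NaHCO3, CH2Cl2, 0 °C to rt; then K2CO3, MeOH, rt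
Reagents that add atoms: 3-chloroperoxybenzoic acid (mCPBA), OOC(=O)c1cccc(Cl)c1
Why: Baeyer–Villiger (Dakin-type) oxidation; the ortho-alkoxy group makes the aryl group migrate so that the formyl group becomes a formate, which methanolysis converts to the O5 phenol, while the buffered medium spares the diethyl acetal.

Step 3
Reactants: 5 5-bromo-2-(2,2-diethoxyethoxy)-3-methoxyphenol
Product: 6 [5-bromo-2-(2,2-diethoxyethoxy)-3-methoxyphenoxy]tri(propan-2-yl)silane
Conditions: TIPSCl, imidazole, DMF, rt
Reagents that add atoms: chlorotri(propan-2-yl)silane (TIPSCl), CC(C)[Si](Cl)(C(C)C)C(C)C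
Why: Standard silylation of a phenol; the bulky aryl TIPS ether should survive the aqueous acid of step 4 and the amine/acid medium of step 6, and is later cleaved by fluoride without touching the MOM ether.

Step 4
Reactants: 6 [5-bromo-2-(2,2-diethoxyethoxy)-3-methoxyphenoxy]tri(propan-2-yl)silane
Product: 7 2-{4-bromo-2-methoxy-6-[tri(propan-2-yl)silyloxy]phenoxy}acetaldehyde
Conditions: CF3CO2H, H2O, CHCl3, 0 °C to rt; used crude
Reagents that add atoms: water, O
Why: Acid-catalysed acetal hydrolysis; aryl silyl ethers and aryl alkyl ethers are stable to aqueous trifluoroacetic acid, and the sensitive aryloxyacetaldehyde is carried on without purification.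

Step 5
Reactants: 8 vanillin (4-hydroxy-3-methoxybenzaldehyde)
Product: 9 3-methoxy-4-(methoxymethoxy)benzaldehyde
Conditions: MOMCl, iPr2NEt, CH2Cl2, 0 °C to rt
Reagents that add atoms: chloromethyl methyl ether (MOMCl), COCCl
Why: O-alkylation of the phenol to its MOM acetal, a routine protection that is stable to base, fluoride, hydride and palladium and leaves by mild acid at the end.

Step 6
Reactants: 7 2-{4-bromo-2-methoxy-6-[tri(propan-2-yl)silyloxy]phenoxy}acetaldehyde; 9 3-methoxy-4-(methoxymethoxy)benzaldehyde
Product: 10 (Z)-2-{4-bromo-2-methoxy-6-[tri(propan-2-yl)silyloxy]phenoxy}-3-[3-methoxy-4-(methoxymethoxy)phenyl]prop-2-enal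
Conditions: pyrrolidine (30 mol%), 4-(dimethylamino)benzoic acid (30 mol%), CH2Cl2, rt, 7 added slowly to 9 (1.5 equiv)
Reagents that add atoms: none
Why: Amine/acid-catalysed crossed aldol (Mannich-type) condensation; the enamine of the only enolisable partner 7 adds to the iminium ion of non-enolisable 9 and loss of pyrrolidine gives the enal. The geometry with ring C trans to the formyl group (Z by the priority rules) is the thermodynamic one, and slow addition of 7 to excess 9 limits self-condensation.

Step 7
Reactants: 10 (Z)-2-{4-bromo-2-methoxy-6-[tri(propan-2-yl)silyloxy]phenoxy}-3-[3-methoxy-4-(methoxymethoxy)phenyl]prop-2-enal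
Product: 11 (Z)-2-(4-bromo-2-hydroxy-6-methoxyphenoxy)-3-[3-methoxy-4-(methoxymethoxy)phenyl]prop-2-enal
Conditions: nBu4NF, AcOH (1:1.2), THF, 0 °C; used at once
Reagents that add atoms: none
Why: Fluoride desilylation of an aryl silyl ether; the acetic acid buffer keeps the liberated O5 phenol protonated so that it should not add to the enal without the chiral catalyst, and the MOM ether, enal and aryl bromide are inert to fluoride.

Step 8
Reactants: 11 (Z)-2-(4-bromo-2-hydroxy-6-methoxyphenoxy)-3-[3-methoxy-4-(methoxymethoxy)phenyl]prop-2-enal
Product: 13 [(2S,3S)-6-bromo-8-methoxy-3-[3-methoxy-4-(methoxymethoxy)phenyl]-2,3-dihydro-1,4-benzodioxin-2-yl]methanol, via trans aldehyde 12 (not isolated)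
Conditions: 9-amino-9-deoxy-epi-quinine (20 mol%), CF3CO2H (40 mol%), toluene, 0 °C to rt; then MeOH, NaBH4, −20 °C
Reagents that add atoms: none
Why: Proposed new method: the primary amine condenses with the α-branched enal 11 to an iminium ion (a secondary amine would be too hindered), which restores electrophilicity at C7' despite the donor aryl and α-aryloxy groups; the free O5 hydroxyl of ring A adds to C7', and the resulting enamine is protonated at C8' and hydrolysed to aldehyde 12, (2R,3S)-6-bromo-8-methoxy-3-[3-methoxy-4-(methoxymethoxy)phenyl]-2,3-dihydro-1,4-benzodioxine-2-carbaldehyde. The closest known reactions are amine-catalysed intramolecular oxa-Michael additions of phenols to enals and enones (chromans, flavanones), cinchona primary-amine iminium catalysis of conjugate additions to α-substituted enals, and the base-mediated closure of 2-(2-hydroxyaryloxy)acrylates to benzodioxane-2-carboxylates; their combination on an α-aryloxy enal is new. The dioxane ring closes 6-endo-trig, since both alkene carbons C7' and C8' end up in the ring, and rotation about the O4–C8' bond places O5 over the π face at C7'. C7' is set by the catalyst: the cinchona framework covers one face of the iminium ion and its protonated quinuclidine/trifluoroacetate pair is expected to guide the phenol to the open face. C8' is set by enamine protonation and, because it remains epimerisable through the catalyst-bound enamine, it should settle in the more stable trans relationship to C7' (the C8' descriptor changes from R in 12 to S in 13 only because the priorities change on reduction). The step needs 1,4- over 1,2-addition (the 1,2-adduct is a reversible lactol or hemiaminal), no uncatalysed racemic closure (only one free phenol, no free base, apolar solvent) and no reversal of the C–O bond formation; the last is secured by adding NaBH4 to the same flask, which converts 12 to alcohol 13, where neither retro-addition nor epimerisation at C8' is possible.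

Step 9
Reactants: 13 [(2S,3S)-6-bromo-8-methoxy-3-[3-methoxy-4-(methoxymethoxy)phenyl]-2,3-dihydro-1,4-benzodioxin-2-yl]methanol; 14 3,3-diethoxyprop-1-ene (acrolein diethyl acetal)
Product: 16 (E)-3-[(2S,3S)-2-(hydroxymethyl)-8-methoxy-3-[3-methoxy-4-(methoxymethoxy)phenyl]-2,3-dihydro-1,4-benzodioxin-6-yl]prop-2-enal, via diethyl acetal 15 (not isolated)
Conditions: Pd(OAc)2 (5 mol%), nBu4NOAc, K2CO3, KCl, DMF, 90 °C; then 2 M HCl, rt
Reagents that add atoms: water, O
Why: Mizoroki–Heck reaction; zerovalent palladium formed from Pd(OAc)2 inserts into the C1–Br bond, the aryl group adds to the terminal carbon of 14 and syn β-hydride elimination gives the (E)-cinnamyl acetal, this phosphine-free acetate/chloride medium being the known way to favour the unsaturated acetal over the ester. Brief dilute acid unmasks the enal; with the ring C phenol still capped and C8' at the alcohol level, neither stereocentre is at risk under the basic coupling conditions.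

Step 10
Reactants: 16 (E)-3-[(2S,3S)-2-(hydroxymethyl)-8-methoxy-3-[3-methoxy-4-(methoxymethoxy)phenyl]-2,3-dihydro-1,4-benzodioxin-6-yl]prop-2-enal
Product: 17 (7'S,8'S)-nocomtal, (E)-3-[(2S,3S)-3-(4-hydroxy-3-methoxyphenyl)-2-(hydroxymethyl)-8-methoxy-2,3-dihydro-1,4-benzodioxin-6-yl]prop-2-enal
Conditions: 3 M HCl, THF, 40 °C
Reagents that add atoms: none
Why: Acid-catalysed hydrolysis of the aryl MOM acetal frees the ring C phenol; C8' has no acidic hydrogen at the alcohol level, and any reversible ionisation at C7' should re-close to the more stable trans ring, so the (7'S,8'S) configuration is expected to persist.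

## Compound list

1 | 5-bromo-2-hydroxy-3-methoxybenzaldehyde (5-bromo-o-vanillin) | COc1cc(Br)cc(C=O)c1O | starting material
2 | 2-bromo-1,1-diethoxyethane (bromoacetaldehyde diethyl acetal) | CCOC(CBr)OCC | starting material
3 | 5-bromo-2-(2,2-diethoxyethoxy)-3-methoxybenzaldehyde | COc1cc(Br)cc(C=O)c1OCC(OCC)OCC | intermediate
4 | 5-bromo-2-(2,2-diethoxyethoxy)-3-methoxyphenyl formate | COc1cc(Br)cc(OC=O)c1OCC(OCC)OCC | intermediate
5 | 5-bromo-2-(2,2-diethoxyethoxy)-3-methoxyphenol | COc1cc(Br)cc(O)c1OCC(OCC)OCC | intermediate
6 | [5-bromo-2-(2,2-diethoxyethoxy)-3-methoxyphenoxy]tri(propan-2-yl)silane | COc1cc(Br)cc(O[Si](C(C)C)(C(C)C)C(C)C)c1OCC(OCC)OCC | intermediate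
7 | 2-{4-bromo-2-methoxy-6-[tri(propan-2-yl)silyloxy]phenoxy}acetaldehyde | COc1cc(Br)cc(O[Si](C(C)C)(C(C)C)C(C)C)c1OCC=O | intermediate
8 | vanillin (4-hydroxy-3-methoxybenzaldehyde) | COc1cc(C=O)ccc1O | starting material
9 | 3-methoxy-4-(methoxymethoxy)benzaldehyde | COCOc1ccc(C=O)cc1OC | intermediate
10 | (Z)-2-{4-bromo-2-methoxy-6-[tri(propan-2-yl)silyloxy]phenoxy}-3-[3-methoxy-4-(methoxymethoxy)phenyl]prop-2-enal | O=C/C(Oc1c(OC)cc(Br)cc1O[Si](C(C)C)(C(C)C)C(C)C)=C/c1ccc(OCOC)c(OC)c1 | intermediate
11 | (Z)-2-(4-bromo-2-hydroxy-6-methoxyphenoxy)-3-[3-methoxy-4-(methoxymethoxy)phenyl]prop-2-enal | O=C/C(Oc1c(OC)cc(Br)cc1O)=C/c1ccc(OCOC)c(OC)c1 | intermediate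
12 | (2R,3S)-6-bromo-8-methoxy-3-[3-methoxy-4-(methoxymethoxy)phenyl]-2,3-dihydro-1,4-benzodioxine-2-carbaldehyde (trans) | COc1cc([C@@H]2Oc3cc(Br)cc(OC)c3O[C@H]2C=O)ccc1OCOC | intermediate
13 | [(2S,3S)-6-bromo-8-methoxy-3-[3-methoxy-4-(methoxymethoxy)phenyl]-2,3-dihydro-1,4-benzodioxin-2-yl]methanol | COc1cc([C@@H]2Oc3cc(Br)cc(OC)c3O[C@H]2CO)ccc1OCOC | intermediate
14 | 3,3-diethoxyprop-1-ene (acrolein diethyl acetal) | C=CC(OCC)OCC | starting material
15 | [(2S,3S)-6-[(E)-3,3-diethoxyprop-1-enyl]-8-methoxy-3-[3-methoxy-4-(methoxymethoxy)phenyl]-2,3-dihydro-1,4-benzodioxin-2-yl]methanol | COc1cc([C@@H]2Oc3cc(/C=C/C(OCC)OCC)cc(OC)c3O[C@H]2CO)ccc1OCOC | intermediate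
16 | (E)-3-[(2S,3S)-2-(hydroxymethyl)-8-methoxy-3-[3-methoxy-4-(methoxymethoxy)phenyl]-2,3-dihydro-1,4-benzodioxin-6-yl]prop-2-enal | COc1cc([C@@H]2Oc3cc(/C=C/C=O)cc(OC)c3O[C@H]2CO)ccc1OCOC | intermediate
17 | (7'S,8'S)-nocomtal, (E)-3-[(2S,3S)-3-(4-hydroxy-3-methoxyphenyl)-2-(hydroxymethyl)-8-methoxy-2,3-dihydro-1,4-benzodioxin-6-yl]prop-2-enal | COc1cc([C@@H]2Oc3cc(/C=C/C=O)cc(OC)c3O[C@H]2CO)ccc1O | target

## Step count and least certain steps

Total: 10 steps. Longest linear sequence: 9 steps (steps 1–4 and 6–10 from 1); step 5 is a one-step branch.

**Step 8 (key step, proposed new method).**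
- *What may go wrong:* slow iminium formation and turnover, because the enal is α-branched and C7' carries two donor groups; erosion of enantiopurity through reversal of the C–O bond formation or through uncatalysed closure of the free phenol; an unpredicted sense of facial selectivity (see the assumption); minor loss of material through hydride reduction of catalyst-bound imine.
- *Fallback (known chemistry):* it sets out from 11. A catalytic amount of K2CO3 in MeCN at rt closes the ring through the phenoxide, as in the classical benzodioxane synthesis from catechols and 2-aryloxyacrylates, and gives the racemic trans aldehyde F1. This is reduced in the same flask with NaBH4 in MeOH to the racemic trans alcohol F2. Separation of F2 by preparative chromatography on a chiral stationary phase gives the (2S,3S) enantiomer, which is 13, where the route is rejoined. Half of the material is lost.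

**Step 6.**
- *What may go wrong:* self-condensation of the enolisable aldehyde 7 outrunning the cross-condensation with the electron-rich, weakly electrophilic 9, or incomplete elimination to the enal.
- *Fallback:* it sets out from 7 and changes to a stoichiometric directed aldol. Condensation of 7 with cyclohexylamine (MgSO4, CH2Cl2) gives the N-cyclohexylimine F3. Deprotonation with lithium diisopropylamide in THF at −78 °C and addition of 9 gives the β-hydroxy imine F4 as a diastereomer mixture. Aqueous oxalic acid hydrolyses the imine and dehydrates the aldol, returning to the route at 10.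

**Step 9.**
- *What may go wrong:* slow oxidative addition into the electron-rich C1–Br bond, and β-hydride elimination toward the acetal carbon, which after hydrolysis leads to the saturated ester instead of the enal.
- *Fallback:* it sets out from 13 and replaces the Heck reaction by a Suzuki–Miyaura coupling with commercial (E)-2-(3,3-diethoxyprop-1-enyl)-4,4,5,5-tetramethyl-1,3,2-dioxaborolane [Pd(dppf)Cl2, K3PO4, dioxane/H2O, 80 °C]. Position and geometry of the double bond are then fixed by the boronate. The product is the same acetal 15, and acidic work-up returns to the route at 16. This fallback makes no compound outside the compound list (F0).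

**Step 10.**
- *What may go wrong:* during the time an aryl MOM ether needs in acid, ionisation of the C7'–O5 bond with solvolytic ring opening, or acid-promoted addition to and oligomerisation of the enal.
- *Fallback:* it sets out from 13 and reverses the order of events, so that the enal never meets MOM-cleaving acid. The MOM group is removed at the bromide stage (3 M HCl, THF, 40 °C) to give bromophenol F5. Heck coupling of F5 with 14 under a weaker base [Pd(OAc)2, nBu4NOAc, NaHCO3, KCl, DMF, 90 °C] gives the phenolic diethyl acetal F6. A few minutes in 1 M HCl at rt then gives 17 directly.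

## Further compounds

F1 | step 8 | racemic trans-6-bromo-8-methoxy-3-[3-methoxy-4-(methoxymethoxy)phenyl]-2,3-dihydro-1,4-benzodioxine-2-carbaldehyde (both enantiomers shown) | COc1cc([C@@H]2Oc3cc(Br)cc(OC)c3O[C@H]2C=O)ccc1OCOC.COc1cc([C@H]2Oc3cc(Br)cc(OC)c3O[C@@H]2C=O)ccc1OCOC
F2 | step 8 | racemic trans-{6-bromo-8-methoxy-3-[3-methoxy-4-(methoxymethoxy)phenyl]-2,3-dihydro-1,4-benzodioxin-2-yl}methanol (both enantiomers shown) | COc1cc([C@@H]2Oc3cc(Br)cc(OC)c3O[C@H]2CO)ccc1OCOC.COc1cc([C@H]2Oc3cc(Br)cc(OC)c3O[C@@H]2CO)ccc1OCOC
F3 | step 6 | (E)-N-cyclohexyl-2-{4-bromo-2-methoxy-6-[tri(propan-2-yl)silyloxy]phenoxy}ethan-1-imine | COc1cc(Br)cc(O[Si](C(C)C)(C(C)C)C(C)C)c1OC/C=N/C1CCCCC1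
F4 | step 6 | 2-{4-bromo-2-methoxy-6-[tri(propan-2-yl)silyloxy]phenoxy}-3-(cyclohexylimino)-1-[3-methoxy-4-(methoxymethoxy)phenyl]propan-1-ol (mixture of diastereomers) | COc1cc(Br)cc(O[Si](C(C)C)(C(C)C)C(C)C)c1OC(/C=N/C1CCCCC1)C(O)c1ccc(OCOC)c(OC)c1
F0 | step 9 | none | none
F5 | step 10 | 4-[(2S,3S)-7-bromo-3-(hydroxymethyl)-5-methoxy-2,3-dihydro-1,4-benzodioxin-2-yl]-2-methoxyphenol | COc1cc([C@@H]2Oc3cc(Br)cc(OC)c3O[C@H]2CO)ccc1O
F6 | step 10 | 4-[(2S,3S)-7-[(E)-3,3-diethoxyprop-1-enyl]-3-(hydroxymethyl)-5-methoxy-2,3-dihydro-1,4-benzodioxin-2-yl]-2-methoxyphenol | COc1cc([C@@H]2Oc3cc(/C=C/C(OCC)OCC)cc(OC)c3O[C@H]2CO)ccc1O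
A1 | alternative 1 | 4-bromo-2-methoxy-6-{[tri(propan-2-yl)silyl]oxy}phenol | COc1cc(Br)cc(O[Si](C(C)C)(C(C)C)C(C)C)c1O
A2 | alternative 1 | ethyl diazoacetate | CCOC(=O)C=[N+]=[N-]
A3 | alternative 1 | 4-formyl-2-methoxyphenyl acetate (vanillin acetate) | COc1cc(C=O)ccc1OC(C)=O
A4 | alternative 1 | ethyl (2R,3S)-3-(4-acetoxy-3-methoxyphenyl)-2-{4-bromo-2-methoxy-6-[tri(propan-2-yl)silyloxy]phenoxy}-3-hydroxypropanoate | COc1cc([C@H](O)[C@@H](Oc2c(OC)cc(Br)cc2O[Si](C(C)C)(C(C)C)C(C)C)C(=O)OCC)ccc1OC(C)=O
A5 | alternative 2 | 4-{[(2R)-1-{[tert-butyl(dimethyl)silyl]oxy}-3-(4-hydroxy-3-methoxyphenyl)propan-2-yl]oxy}-3-hydroxy-5-methoxybenzaldehyde | COc1cc(C[C@H](CO[Si](C)(C)C(C)(C)C)Oc2c(OC)cc(C=O)cc2O)ccc1O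
A6 | alternative 2 | (2S,3S)-2-({[tert-butyl(dimethyl)silyl]oxy}methyl)-3-(4-hydroxy-3-methoxyphenyl)-8-methoxy-2,3-dihydro-1,4-benzodioxine-6-carbaldehyde | COc1cc([C@@H]2Oc3cc(C=O)cc(OC)c3O[C@H]2CO[Si](C)(C)C(C)(C)C)ccc1O
A7 | alternative 3 | methyl 4-bromo-3-hydroxy-5-methoxybenzoate | COC(=O)c1cc(O)c(Br)c(OC)c1
A8 | alternative 3 | tert-butyl({(2S,3R)-3-[3-methoxy-4-(methoxymethoxy)phenyl]oxiran-2-yl}methoxy)dimethylsilane (cis-epoxide) | COCOc1ccc([C@H]2O[C@H]2CO[Si](C)(C)C(C)(C)C)cc1OC
A9 | alternative 3 | methyl (2S,3S)-2-({[tert-butyl(dimethyl)silyl]oxy}methyl)-8-methoxy-3-[3-methoxy-4-(methoxymethoxy)phenyl]-2,3-dihydro-1,4-benzodioxine-6-carboxylate | COc1cc([C@@H]2Oc3cc(C(=O)OC)cc(OC)c3O[C@H]2CO[Si](C)(C)C(C)(C)C)ccc1OCOC
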